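The route rests on disconnecting the C3–C1' bond together with O1–C2, which opens the pyran-4-one ring (ring C) to an o-hydroxyaryl enaminone. The key step exploits the push–pull unit O1–C2=C3–C4=O of ring C: in the open enaminone, C3 is a nucleophilic α-carbon and C2 a latent iminium carbon. A visible-light photoredox Meerwein arylation with 2,3,4-trimethoxybenzenediazonium tetrafluoroborate places the aryl radical on C3; the phenol oxygen then closes onto C2 and dimethylamine is lost, so the C3–C1' bond and ring C form in one operation from an acyclic precursor. Both partners come in one step each from commercial materials.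

Key step: step 3

Remark on the chemistry: the target has no stereocentre and no stereogenic double bond, so it is achiral and no enantiocontrol is required.

Step 1
Reactants: 1 1-(2-hydroxy-4,5-dimethoxyphenyl)ethan-1-one (2'-hydroxy-4',5'-dimethoxyacetophenone)
Product: 2 (E)-3-(dimethylamino)-1-(2-hydroxy-4,5-dimethoxyphenyl)prop-2-en-1-one
Conditions: DMF-DMA (2 equiv), PhMe, 100 °C; evaporate, crystallise (no silica)
Reagents that add atoms: N,N-dimethylformamide dimethyl acetal, COC(OC)N(C)C
Why: Aminomethylenation of an aryl methyl ketone with DMF-DMA (enaminone condensation) should give the thermodynamically favoured E enaminone, while the phenol, hydrogen-bonded to the carbonyl, should stay unmethylated at this temperature.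

Step 2
Reactants: 3 2,3,4-trimethoxyaniline
Product: 4 2,3,4-trimethoxybenzenediazonium tetrafluoroborate
Conditions: NaNO2, 48% aq. HBF4, H2O, 0 °C; precipitate with cold Et2O, store cold in the dark
Reagents that add atoms: sodium nitrite, [Na+].[O-]N=O; tetrafluoroboric acid, [H+].F[B-](F)(F)F
Why: Diazotization of a primary arylamine in strong acid keeps the free amine concentration low, which suppresses triazene and azo formation, and the non-nucleophilic tetrafluoroborate counter-ion should make the methoxy-substituted salt isolable.

Step 3
Reactants: 2 (E)-3-(dimethylamino)-1-(2-hydroxy-4,5-dimethoxyphenyl)prop-2-en-1-one; 4 2,3,4-trimethoxybenzenediazonium tetrafluoroborate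
Product: 6 6,7,2',3',4'-pentamethoxyisoflavone, via 2-(dimethylamino)isoflavanone 5 (not isolated)
Conditions: Ru(bpy)3(PF6)2 (1 mol%), degassed MeCN, blue LEDs (450 nm), 20 °C, 4 (1.5 equiv) added slowly; aq. NaHCO3 work-up
Reagents that add atoms: none
Why: Photoexcited Ru(II) reduces 4 by single-electron transfer, loss of N2 gives the 2,3,4-trimethoxyphenyl radical, this adds to the α-carbon of 2 (the future C3) to form the C3–C1' bond, and the resulting α-amino radical at the future C2 is oxidised to an iminium ion by Ru(III) or by a further molecule of 4 in a radical chain. The closest known reaction type is the visible-light photoredox Meerwein arylation of enaminones, enamides and enol acetates with arenediazonium salts, run here as a domino C–H arylation/chromone annulation. The phenol oxygen closes ring C by 6-exo-trig attack on the iminium carbon to give aminal 5, and β-elimination of dimethylamine, assisted by the acid set free, should aromatise 5 to the chromone. No stereocentre is created in the product, because the two transient sp3 centres of 5 (C2 and C3) are erased by the elimination. The step needs regioselectivity for C-α over C-β and over the two arene rings, which the push–pull polarisation of the enaminone secures (largest HOMO coefficient at C-α, nitrogen-stabilised radical after addition). It also needs chemoselectivity for the radical path over polar azo coupling at the same carbon, which the low electrophilicity of the trimethoxy-substituted diazonium ion and its low stationary concentration should favour.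

Compound list
1 | 1-(2-hydroxy-4,5-dimethoxyphenyl)ethan-1-one | CC(=O)c1cc(OC)c(OC)cc1O | starting material
2 | (E)-3-(dimethylamino)-1-(2-hydroxy-4,5-dimethoxyphenyl)prop-2-en-1-one | CN(C)/C=C/C(=O)c1cc(OC)c(OC)cc1O | intermediate
3 | 2,3,4-trimethoxyaniline | COc1ccc(N)c(OC)c1OC | starting material
4 | 2,3,4-trimethoxybenzenediazonium tetrafluoroborate | COc1ccc([N+]#N)c(OC)c1OC.F[B-](F)(F)F | intermediate
5 | 2-(dimethylamino)-6,7-dimethoxy-3-(2,3,4-trimethoxyphenyl)chroman-4-one (mixture of stereoisomers, not isolated) | CN(C)C1Oc2cc(OC)c(OC)cc2C(=O)C1c1ccc(OC)c(OC)c1OC | intermediate
6 | 6,7,2',3',4'-pentamethoxyisoflavone (6,7-dimethoxy-3-(2,3,4-trimethoxyphenyl)-4H-chromen-4-one) | COc1cc2occ(-c3ccc(OC)c(OC)c3OC)c(=O)c2cc1OC | target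

Total step count: 3
Longest linear sequence: 2 steps (1 → 2 → 6, or 3 → 4 → 6)

Steps most likely to fail

Step 3. Polar azo coupling of the diazonium ion at C-α of the enaminone may run ahead of electron transfer, and the aryl radical may be lost by hydrogen abstraction from the solvent or by addition to the electron-rich arene rings. The fallback sets out from 2 and comes back at 6. Iodine-induced cyclisation of 2 (I2, CHCl3, 20 °C) should give 3-iodo-6,7-dimethoxy-4H-chromen-4-one F1. Suzuki–Miyaura coupling of this with commercial (2,3,4-trimethoxyphenyl)boronic acid (COc1ccc(B(O)O)c(OC)c1OC) under Pd(dppf)Cl2, K2CO3, dioxane/H2O, 80 °C should form the same C3–C1' bond by a two-electron cross-coupling and give 6.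

Step 2. The diazonium ion may couple with not yet diazotized electron-rich aniline, and the salt may decompose during isolation or storage (hydrolysis, or loss of the ortho O-methyl group to a quinone diazide). The fallback sets out from 3 and comes back at 4. Compound 3 is diazotized in aq. HCl with NaNO2 at 0 °C and the solution is run at once into pyrrolidine/K2CO3, which should give the bench-stable triazene 1-[(E)-(2,3,4-trimethoxyphenyl)diazenyl]pyrrolidine F2 as a masked diazonium ion. Treatment of this with HBF4·OEt2 (2 equiv, no excess) in MeCN at 0 °C should release 4 in solution directly before the irradiation of step 3.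

Step 1. The acetal may O-methylate the phenol on prolonged heating, and the enaminone may close under acid to the 3-unsubstituted chromone during purification. The fallback sets out from 1 and comes back at 2. Claisen formylation of 1 with ethyl formate and NaH (3 equiv) in THF, followed by mild acid work-up, should give 2-hydroxy-6,7-dimethoxychroman-4-one F3, the cyclic hemiacetal of the β-keto aldehyde. Condensation of this with dimethylamine (2 M in THF, EtOH, 20 °C) should open the hemiacetal and give 2. Any 6,7-dimethoxychromone formed by dehydration should be opened by the same amine to 2.

Further compounds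
F1 | step 3 | 3-iodo-6,7-dimethoxy-4H-chromen-4-one | COc1cc2occ(I)c(=O)c2cc1OC
F2 | step 2 | 1-[(E)-(2,3,4-trimethoxyphenyl)diazenyl]pyrrolidine | COc1ccc(/N=N/N2CCCC2)c(OC)c1OC
F3 | step 1 | 2-hydroxy-6,7-dimethoxychroman-4-one | COc1cc2OC(O)CC(=O)c2cc1OC
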